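In a one-step world, target appears as starting material disappears; the runs below do something else.

| flask | starting material | temperature | remark | time |
|---|---|---|---|---|
| east | 0.33 M | 24 °C | run made earlier |  |
| south-west | 0.73 M | 32 °C | run made earlier |  |
| north | 1.5 M | 24 °C | run made earlier |  |
| amber | 1.5 M | 35 °C |  | 120 h |
| teal | 0.40 M | 20 °C |  | 40 h |

| run | time / h | target / % | starting material / % |
|---|---|---|---|
| east | 2.00 | 5.1 | 2.2 |
| east | 5.00 | 14.6 | 1.6 |
| east | 10.0 | 21.8 | 0 |
| east | 15.0 | 27.8 | 0 |
| east | 20.0 | 29.9 | 0.2 |
| south-west | 2.00 | 16.0 | 0.9 |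
| south-west | 4.00 | 23.6 | 0 |
| south-west | 6.00 | 28.3 | 0 |
| south-west | 8.00 | 29.5 | 0.8 |
| south-west | 12.0 | 29.8 | 0 |
| north | 1.50 | 4.4 | 2.8 |
| north | 3.00 | 6.0 | 0 |
| north | 6.00 | 10.9 | 0 |
| north | 10.0 | 15.1 | 1.0 |
| north | 20.0 | 18.6 | 0 |

(readings scatter by 1 percentage point)



1. which of the two ends with the higher amount of target, in percent of the starting material charged ("neither" if they lie within 2 percentage points) (amber / teal / neither)
2. target at the end, in percent of the starting material charged, amber
3. target at the end, in percent of the starting material charged, teal

Read down the east table. After 2.00 h the flask holds 2.2% of starting material and 5.1% of target, yet target climbs to 29.9% by 20.0 h, so target forms from a hidden stage through a slow first-order step, the rate-limiting step for target.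

For such a rise, the reading at twice a time divided by the reading at that time is 1 + exp(−kt), and the ceiling drops out. Two pairs of readings per run give k = 0.120 h⁻¹ in east and 0.359 h⁻¹ in south-west, both with the scatter of the readings.

Teal at 20 °C lies as far below east as the midpoint of the span from 24 °C to 32 °C lies above it, so my reckoning divides east's k by the square root of that factor, giving 0.0695 h⁻¹. The number of turnovers, N = kt, the slow step's rate constant times the time, is then 2.78 for teal, which puts teal at 93.8% of its ceiling. Amber is warmer than south-west, and even south-west's k gives it 43.1 turnovers. Turnovers therefore leave the ceilings to compare. North, with c(starting material) at 1.5 M, reads 18.6% at 20.0 h, against 29.9% for east at 0.33 M.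

The forecast gives amber 23% (18.5% to 27%), teal 27.5% (24% to 31%), and names teal: “The plateau falls with concentration, which suggests a higher-order loss in the fast step.”

The flasks give amber 26.6% and teal 26.1%, so the answer is neither.

    starting material → side product A (k = 0.580 h⁻¹, Ea = 82.0 kJ mol⁻¹)
    starting material → intermediate A (k = 0.373 h⁻¹, Ea = 99.0 kJ mol⁻¹)
    starting material → intermediate B (k = 0.0875 h⁻¹, Ea = 102 kJ mol⁻¹)
    intermediate A → target (k = 0.0951 h⁻¹, Ea = 93.0 kJ mol⁻¹)
    intermediate B → side product A (k = 0.133 h⁻¹, Ea = 101 kJ mol⁻¹)
    2 starting material → self-condensation product (k = 0.935 M⁻¹ h⁻¹, Ea = 52.0 kJ mol⁻¹)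
    starting material + intermediate A → side product B (k = 0.0656 M⁻¹ h⁻¹, Ea = 86.0 kJ mol⁻¹)
    (constants at 20 °C)

Teal stands at 97.8% of its value at ten times the time, and that value, 26.7%, lies level with amber's 26.6%, so the tie lies in the ceilings. With the turning of 2 starting material into self-condensation product taken away, amber gives 40.2% instead of 26.6% and teal 34.4% instead of 26.1%, so this step, a part of the story, costs amber 14 percentage points against teal's 8.4 points. Amber's difference in temperature pulls the other way: with it taken away, amber gives 16.9%.

Teal stopped at 10 h has, scaled from the 2.78 turnovers reckoned from the readings for 40 h, 0.695 turnovers, which predicts 13.4% target; the computed flask holds 15.5%.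

The readings are calculated from invented constants.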